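## The problem

Compound 16 is (2S)-8-geranyl-5-hydroxy-7-methoxyflavanone. Ring C (O1, C2, C3, C4) is fused to a phloroglucinol-type ring A that keeps a single hydrogen (C6), and C2 carries an unsubstituted phenyl group. Ring A is a regiochemical problem: its three oxygens end as three different functions (free hydroxyl at C5, methyl ether at C7, ring oxygen O1), the geranyl chain sits at C8 between the C7 oxygen and O1, and the acyl carbon C4 is attached at C4a between O1 and the C5 oxygen. C2 is the only stereocentre, so nothing in the molecule can relay its configuration and a reagent has to set it. C2 is also fragile: an enolate at C3 expels O1 (retro-oxa-Michael) and recloses without memory, so base must be kept away once C2 is set. The geranyl chain has two trisubstituted alkenes, one of fixed 2E geometry. They rule out hydrogenation, electrophilic halogen next to a free ortho phenol (haloetherification) and strong protic or Lewis acids (cation–olefin cyclisation). The enabling feature is that ring C is only the three-carbon bridge C4–C3–C2 between C4a and O1, with a plain aryl group on C2. An ortho-iodophenol (iodine on C4a, hydroxyl as O1), carbon monoxide (C4) and phenylacetylene (C3, C2 and the phenyl ring) contain every atom of it. In addition, the C5 oxygen is peri to the C4 carbonyl, so chelation can tell it from the C7 oxygen at the end.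

## Retrosynthesis

**16 from 15.** The last cut is the O–CH3 bond at C5. Flavanone 15 carries methyl ethers at both C5 and C7. This is chosen over an acetal at O5 because the two ether oxygens of ring A can then start as the two equivalent methoxy groups of 3,5-dimethoxyphenol 1, so no phloroglucinol hydroxyl has to be told from another by a statistical or sterically biased protection. The forward step must cleave only the ether chelated to the C4 carbonyl and leave the C7 ether, the geranyl alkenes and C2 alone.

**15 from 13.** Removing the two hydrogens at C2 and C3 leads to flavone 13, which has no stereocentre. This is preferred to building C2 in an open chain, because a β-aryloxy ketone with a defined C2 would have to survive every later step. The forward step is an enantioselective conjugate reduction that delivers hydride to one face of C2, ignores the isolated alkenes, and holds the ketone as silyl enol ether 14 until work-up.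

**13 from 8, 9 and 10.** This is the central disconnection. Three bonds are cut, C4a–C4, C4–C3 and O1–C2, and ring C falls apart into iodophenol 8, carbon monoxide 9 and phenylacetylene 10. The neighbouring disconnections (aldol condensation of an acetophenone followed by oxa-Michael closure, or O-acylation and base-induced acyl shift) need a ring A ketone and strong base, and the first gives racemic flavanone directly. Here the precursor is a single arene with one halogen, and the product has the correct oxidation level at C4. The forward reaction must favour CO insertion over direct alkynylation and 6-endo over 5-exo closure. Ring A regiochemistry is not an issue, because the only free hydroxyl of 8 lies between the iodine and the geranyl group. The reaction passes through ynone 11 and enaminone 12.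

**8 from 7 and 5.** The phenol of 8 is masked as the methoxymethyl ether 7, and the C–I bond is cut back to arene 5 through aryllithium 6. Directed metalation is chosen over electrophilic iodination of a free phenol. An iodonium source with an ortho-geranylphenol invites iodoetherification, and the position para to the hydroxyl would compete. In 5 the acetal has one free ortho position left, so the lithiation site is unambiguous.

**5 from 2 and 3, and 2 from 1.** The aryl–CH2 bond is cut to aryllithium 4 and geranyl bromide 3. Acetal 2 comes from phenol 1 in one step. The two positions ortho to the acetal in 2 are equivalent, each flanked by the acetal and a methoxy group, so the first metalation also has one productive outcome. The forward step needs SN2 attack at the primary carbon of 3 so that the 2E alkene is not disturbed.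

## Roads not taken

**Alternative 1:** Ring A would be made de novo by a Danheiser benzannulation. Heating 3-ethoxycyclobut-2-en-1-one A2 with the geranyl-bearing alkynyl ether A3 forms C8a–C8, C7–C6 and C8a–C4a through a vinylketene [2+2] addition, four-electron ring opening and six-electron electrocyclisation. The product is 5-ethoxy-2-geranyl-3-methoxyphenol A1.
- Merit: the pericyclic cascade fixes the positions of all four ring A substituents without any directing-group argument. In this respect it is at least as secure as the chosen plan, which relies on the acetal outranking methoxy as a metalation director.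
- Weak points: A3 is a 1-alkoxyalkyne that is not a stock chemical and would need several steps from 3, and A2 must also be prepared. The C5 oxygen emerges as an ethyl ether, which is harder to remove than a methyl ether beside a geranyl chain. A1 still lacks ring C and the stereocentre, so the C4a hydrogen would have to be functionalised afterwards.
- Comparison: the chosen plan reaches the same substitution level (5, then 8) in two to four steps from commodity phenol 1, using the symmetry of 2.

**Alternative 2:** Ring C would be closed at O1–C8a by intramolecular palladium-catalysed aryl etherification (Pd(OAc)2, bulky biaryl phosphine) of the open-chain bromo alcohol A5. The product is the 4-silyloxyflavan A4.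
- Merit: C2 is set in an open chain by ketone reduction, and the ring closure does not touch the C2–O bond. On stereocontrol this road is better than the chosen one.
- Weak points: the aryl bromide of A5 is flanked by the geranyl group and the side chain, which slows oxidative addition and C–O reductive elimination. The secondary benzylic alkoxide on palladium can undergo β-hydride elimination instead. C4 is carried at the alcohol level, so desilylation, oxidation and deprotection follow the ring closure. The arene needs three adjacent carbon and halogen substituents, which is a longer ring A synthesis.
- Comparison: the chosen plan accepts a reagent-controlled reduction of a flavone, and in return forms three bonds and the correct C4 oxidation level in one step from a simpler arene.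

**Alternative 3:** Ring C would be closed at C4–C4a by a Parham cyclisation. Bromine–lithium exchange in the Weinreb amide A7 is followed by attack of the aryllithium on the amide, giving the protected flavanone A6.
- Merit: the flavanone arrives at the right oxidation level with C2 already in place, and only a deprotection remains. This is the shortest endgame of all and needs no enantioselective reduction.
- Weak points: the aryl ether bond of A7 must be made by SN2 displacement at a secondary benzylic carbon by a phenol flanked by bromine and the geranyl group, where elimination and partial ionisation compete. During the exchange, A7 is a β-aryloxy carbonyl compound exposed to an alkyllithium, and deprotonation α to the amide expels the aryloxide.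
- Comparison: the chosen plan creates the fragile β-aryloxy ketone only in the last two steps and never exposes it to base.

Key step: step 5

Remark on naming: geranyl means (2E)-3,7-dimethylocta-2,6-dien-1-yl throughout.

Assumption on the chemistry: the sense of induction of the copper hydride reduction is taken by analogy with β,β-disubstituted cyclic enones. (S)-DTBM-SEGPHOS is written, and the (R)-ligand would be used if a trial on the parent flavone shows the opposite sense.

## Route

Step 1
Reactants: 1 3,5-dimethoxyphenol
Product: 2 1,3-dimethoxy-5-(methoxymethoxy)benzene
Conditions: NaH, MOMCl, DMF, 0 °C to rt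
Reagents that add atoms: chloromethyl methyl ether (MOMCl), COCCl
Why: Williamson-type O-alkylation of the sodium phenoxide with the α-chloro ether; there is one hydroxyl, so no selectivity question arises, and the acetal installed is the directing group for steps 2 and 3.

Step 2
Reactants: 2 1,3-dimethoxy-5-(methoxymethoxy)benzene; 3 geranyl bromide
Product: 5 2-geranyl-1,5-dimethoxy-3-(methoxymethoxy)benzene, via aryllithium 4 (not isolated)
Conditions: n-BuLi, TMEDA, THF, 0 °C; then CuI (10 mol %), 3, −78 °C to rt
Reagents that add atoms: none
Why: Directed ortho-metalation; the acetal and the adjacent methoxy group cooperate in binding lithium, so deprotonation should occur at one of the two equivalent positions between them and not between the two weaker methoxy directors. The aryl nucleophile then displaces bromide at the primary carbon of 3 (copper-assisted SN2 allylation), which leaves the 2E alkene as it is.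

Step 3
Reactants: 5 2-geranyl-1,5-dimethoxy-3-(methoxymethoxy)benzene
Product: 7 2-geranyl-4-iodo-1,5-dimethoxy-3-(methoxymethoxy)benzene, via aryllithium 6 (not isolated)
Conditions: n-BuLi, THF, 0 °C; then I2, −78 °C; aq. Na2S2O3
Reagents that add atoms: iodine, II
Why: Second directed ortho-metalation; only one position ortho to the acetal is left, it is also flanked by a methoxy group, and the geranyl neighbour turns the acetal chain toward this C–H. Trapping the aryllithium with iodine at −78 °C is far faster than any reaction of iodine with the trisubstituted alkenes, and no free phenol is present that could lead to iodoetherification.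

Step 4
Reactants: 7 2-geranyl-4-iodo-1,5-dimethoxy-3-(methoxymethoxy)benzene
Product: 8 2-geranyl-6-iodo-3,5-dimethoxyphenol
Conditions: HCl (1 M in MeOH), rt
Reagents that add atoms: none
Why: Acid-catalysed acetal exchange with methanol frees the phenol; dilute acid at room temperature should stay below what is needed for chroman formation from the ortho-geranylphenol or for protodeiodination of the electron-rich ring.

Step 5
Reactants: 8 2-geranyl-6-iodo-3,5-dimethoxyphenol; 9 carbon monoxide; 10 phenylacetylene
Product: 13 8-geranyl-5,7-dimethoxyflavone, via ynone 11 (not isolated), via enaminone 12 (not isolated)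
Conditions: PdCl2(PPh3)2 (5 mol %), CO (10 bar), Et2NH (solvent), 90 °C, no copper co-catalyst
Reagents that add atoms: none
Why: Zerovalent palladium, formed from PdCl2(PPh3)2 under the reaction conditions, inserts into the C–I bond of 8; the electron-rich aryl group migrates to coordinated CO, and the acylpalladium iodide takes up the acetylide made from 10 and Et2NH and eliminates ynone 11 (C4a–C4 and C4–C3). Diethylamine then adds to the β-carbon of 11 to give enaminone 12, and the phenol displaces the amine at that carbon by addition–elimination (O1–C2), which closes ring C. The closest known reaction type is the palladium-catalysed carbonylative Sonogashira coupling of 2-iodophenols with terminal alkynes in a secondary amine, which gives flavones in one flask. Ring C closes in the 6-endo mode (6-endo-dig counted from 11, 6-endo-trig from 12); the 5-exo mode leading to an aurone would need attack at the α-carbon, which is the electron-rich, unreactive end of the enaminone. No stereocentre is formed. The step needs CO insertion to outrun direct alkynylation, which CO pressure, the absence of copper and the electron-rich aryl group should secure. It also needs a single ring A regiochemistry, which is fixed because the only free hydroxyl of 8 lies between the iodine and the geranyl group, so only the 8-geranyl flavone can form. The geranyl alkenes are attached meta to the palladium-bearing carbon and cannot reach it for a Heck or acylpalladation closure.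

Step 6
Reactants: 13 8-geranyl-5,7-dimethoxyflavone
Product: 15 (2S)-8-geranyl-5,7-dimethoxyflavanone, via silyl enol ether 14 (not isolated)
Conditions: Cu(OAc)2·H2O (5 mol %), (S)-DTBM-SEGPHOS (5.5 mol %), (EtO)2MeSiH, toluene, 0 °C to rt; then 1 M HCl, THF, 0 °C
Reagents that add atoms: none
Why: Copper hydride asymmetric conjugate reduction, known for β,β-disubstituted cyclic enones and chromones; the bisphosphine-bound monovalent copper hydride delivers hydride to one face of C2 and thereby sets 2S, and the copper enolate is silylated by the silane, which regenerates the hydride. Silyl enol ether 14 protects C4 from 1,2-reduction and blocks β-elimination of O1 until the mild acidic work-up; isolated trisubstituted alkenes do not insert into copper hydride under these conditions.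

Step 7
Reactants: 15 (2S)-8-geranyl-5,7-dimethoxyflavanone
Product: 16 (2S)-8-geranyl-5-hydroxy-7-methoxyflavanone
Conditions: MgI2·OEt2 (4 equiv), THF, 60 °C; 1 M HCl work-up
Reagents that add atoms: none
Why: Chelation-controlled ether cleavage, a reaction type known for 5-methoxy-8-prenylflavanones; magnesium bridges the C4 carbonyl and O5, and iodide removes the activated methyl group by SN2, while the C7 ether cannot chelate and should survive. The medium has no base able to enolise C3 and the unsubstituted phenyl ring does not support ionisation at C2, so the stereocentre should hold; the geranyl alkenes see no protic acid.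

## Compound list

1 | 3,5-dimethoxyphenol | COc1cc(O)cc(OC)c1 | starting material
2 | 1,3-dimethoxy-5-(methoxymethoxy)benzene | COCOc1cc(OC)cc(OC)c1 | intermediate
3 | geranyl bromide, (2E)-1-bromo-3,7-dimethylocta-2,6-diene | BrC/C=C(\C)CCC=C(C)C | starting material
4 | [2,4-dimethoxy-6-(methoxymethoxy)phenyl]lithium | [Li]c1c(OCOC)cc(OC)cc1OC | intermediate
5 | 2-geranyl-1,5-dimethoxy-3-(methoxymethoxy)benzene | COCOc1cc(OC)cc(OC)c1C/C=C(\C)CCC=C(C)C | intermediate
6 | [3-geranyl-4,6-dimethoxy-2-(methoxymethoxy)phenyl]lithium | COCOc1c([Li])c(OC)cc(OC)c1C/C=C(\C)CCC=C(C)C | intermediate
7 | 2-geranyl-4-iodo-1,5-dimethoxy-3-(methoxymethoxy)benzene | COCOc1c(I)c(OC)cc(OC)c1C/C=C(\C)CCC=C(C)C | intermediate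
8 | 2-geranyl-6-iodo-3,5-dimethoxyphenol | Oc1c(I)c(OC)cc(OC)c1C/C=C(\C)CCC=C(C)C | intermediate
9 | carbon monoxide | [C-]#[O+] | starting material
10 | phenylacetylene | C#Cc1ccccc1 | starting material
11 | 1-(3-geranyl-2-hydroxy-4,6-dimethoxyphenyl)-3-phenylprop-2-yn-1-one | O=C(C#Cc1ccccc1)c1c(O)c(C/C=C(\C)CCC=C(C)C)c(OC)cc1OC | intermediate
12 | (2E)-3-(diethylamino)-1-(3-geranyl-2-hydroxy-4,6-dimethoxyphenyl)-3-phenylprop-2-en-1-one (drawn as the E isomer; either isomer leads on to 13) | O=C(/C=C(/N(CC)CC)c1ccccc1)c1c(O)c(C/C=C(\C)CCC=C(C)C)c(OC)cc1OC | intermediate
13 | 8-geranyl-5,7-dimethoxyflavone (8-geranyl-5,7-dimethoxy-2-phenyl-4H-chromen-4-one) | COc1cc(OC)c(C/C=C(\C)CCC=C(C)C)c2oc(-c3ccccc3)cc(=O)c12 | intermediate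
14 | (2S)-4-{[diethoxy(methyl)silyl]oxy}-8-geranyl-5,7-dimethoxy-2-phenyl-2H-chromene | COc1cc(OC)c2c(c1C/C=C(\C)CCC=C(C)C)O[C@H](c1ccccc1)C=C2O[Si](C)(OCC)OCC | intermediate
15 | (2S)-8-geranyl-5,7-dimethoxyflavanone | COc1cc(OC)c2c(c1C/C=C(\C)CCC=C(C)C)O[C@H](c1ccccc1)CC2=O | intermediate
16 | (2S)-8-geranyl-5-hydroxy-7-methoxyflavanone | COc1cc(O)c2c(c1C/C=C(\C)CCC=C(C)C)O[C@H](c1ccccc1)CC2=O | target

## Step count and least certain steps

Total step count: 7. Longest linear sequence: 7 steps (1 to 16).

**Step 5 (key step).** The most likely failure is slow oxidative addition at an aryl iodide that is electron-rich and flanked by a phenoxide and a methoxy group. Direct alkynylation without CO uptake and 5-exo closure are the competing paths. The fallback avoids palladium and CO and sets out from 5. Lithiation as in step 3 gives 6, which is acylated with N-methoxy-N-methyl-3-phenylpropiolamide to give the methoxymethyl-protected ynone F1. Treatment of F1 with HCl in MeOH and then with Et2NH frees the phenol (11) and closes the ring through 12, so the route is rejoined at 13.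

**Step 6.** Hydride transfer to an electron-rich vinylogous ester with a peri methoxy group may be slow, and facial discrimination between the phenyl group and O1 at C2 may be incomplete. The fallback sets out from 13. Reduction with an achiral copper hydride (Cu(OAc)2·H2O, 1,2-bis(diphenylphosphino)benzene, the same silane and work-up) gives racemic 8-geranyl-5,7-dimethoxyflavanone F2. Kinetic resolution by asymmetric transfer hydrogenation (RuCl(p-cymene)[(R,R)-TsDPEN], HCO2H/Et3N, taken to about half conversion) is expected to reduce the (2R) ketone faster, to the cis alcohol (2R,4R)-8-geranyl-5,7-dimethoxyflavan-4-ol F3. The unreacted (2S) ketone is separated and rejoins the route as 15. The same resolution can upgrade scalemic material from step 6.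

**Step 7.** Loss of configuration by Lewis-acid-assisted opening and reclosure of ring C, or partial cleavage of the C7 ether, are the main risks, since both ethers and C2 are exposed together. The fallback moves the demethylation in front of the reduction and sets out from 13. MgI2·OEt2 in THF gives 8-geranyl-5-hydroxy-7-methoxyflavone F4, which has no stereocentre to lose. The copper hydride reduction of step 6 is then run on F4 with an extra equivalent of (EtO)2MeSiH. The phenol is silylated in the flask with loss of hydrogen, and conjugate reduction gives the doubly silylated enol ether F5. The 1 M HCl work-up cleaves both silyl groups and gives 16 directly.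

**Step 3.** Deprotonation may stray to the benzylic and allylic CH2 of the geranyl chain or to the position between the two methoxy groups, because both are acidified and the wanted site is crowded. The fallback sets out from 5. The acetal is removed first (HCl, MeOH) to give 2-geranyl-3,5-dimethoxyphenol F6. F6 is iodinated ortho to the hydroxyl with the iodine–morpholine complex in toluene at 0 °C, which relies on hydrogen-bonded delivery of iodine and on the ring carbon being far more nucleophilic than the alkenes. This rejoins the route at 8. It is weaker than step 3 on ortho/para control and on iodoetherification, and is for that reason only the reserve.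

## Further compounds

F1 | step 5 | 1-[3-geranyl-4,6-dimethoxy-2-(methoxymethoxy)phenyl]-3-phenylprop-2-yn-1-one | COCOc1c(C(=O)C#Cc2ccccc2)c(OC)cc(OC)c1C/C=C(\C)CCC=C(C)C
F2 | step 6 | racemic 8-geranyl-5,7-dimethoxyflavanone | COc1cc(OC)c2c(c1C/C=C(\C)CCC=C(C)C)OC(c1ccccc1)CC2=O
F3 | step 6 | (2R,4R)-8-geranyl-5,7-dimethoxyflavan-4-ol | COc1cc(OC)c2c(c1C/C=C(\C)CCC=C(C)C)O[C@@H](c1ccccc1)C[C@H]2O
F4 | step 7 | 8-geranyl-5-hydroxy-7-methoxyflavone | COc1cc(O)c2c(c1C/C=C(\C)CCC=C(C)C)oc(-c1ccccc1)cc2=O
F5 | step 7 | (2S)-4,5-bis{[diethoxy(methyl)silyl]oxy}-8-geranyl-7-methoxy-2-phenyl-2H-chromene | COc1cc(O[Si](C)(OCC)OCC)c2c(c1C/C=C(\C)CCC=C(C)C)O[C@H](c1ccccc1)C=C2O[Si](C)(OCC)OCC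
F6 | step 3 | 2-geranyl-3,5-dimethoxyphenol | COc1cc(O)c(C/C=C(\C)CCC=C(C)C)c(OC)c1
A1 | alternative 1 | 5-ethoxy-2-geranyl-3-methoxyphenol | CCOc1cc(O)c(C/C=C(\C)CCC=C(C)C)c(OC)c1
A2 | alternative 1 | 3-ethoxycyclobut-2-en-1-one | CCOC1=CC(=O)C1
A3 | alternative 1 | (4E)-1-methoxy-5,9-dimethyldeca-4,8-dien-1-yne | COC#CC/C=C(\C)CCC=C(C)C
A4 | alternative 2 | (2S)-4-(tert-butyldimethylsilyloxy)-8-geranyl-7-methoxy-5-(methoxymethoxy)flavan, C4 undefined | COCOc1cc(OC)c(C/C=C(\C)CCC=C(C)C)c2c1C(O[Si](C)(C)C(C)(C)C)C[C@@H](c1ccccc1)O2
A5 | alternative 2 | (1S)-3-[2-bromo-3-geranyl-4-methoxy-6-(methoxymethoxy)phenyl]-3-(tert-butyldimethylsilyloxy)-1-phenylpropan-1-ol | COCOc1cc(OC)c(C/C=C(\C)CCC=C(C)C)c(Br)c1C(O[Si](C)(C)C(C)(C)C)C[C@H](O)c1ccccc1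
A6 | alternative 3 | (2S)-8-geranyl-7-methoxy-5-(methoxymethoxy)flavanone | COCOc1cc(OC)c(C/C=C(\C)CCC=C(C)C)c2c1C(=O)C[C@@H](c1ccccc1)O2
A7 | alternative 3 | (3S)-3-[2-bromo-6-geranyl-5-methoxy-3-(methoxymethoxy)phenoxy]-N-methoxy-N-methyl-3-phenylpropanamide | COCOc1cc(OC)c(C/C=C(\C)CCC=C(C)C)c(O[C@@H](CC(=O)N(C)OC)c2ccccc2)c1Br
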